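Count how many lives the starting complex gets through while a feed runs; that count is what I worked from.

| setting | zeta | epsilon | delta | birch | oak | alder |
|---|---|---|---|---|---|---|
| starting complex | 0.079 M | 0.11 M | 0.17 M | 0.079 M | 0.079 M | 0.079 M (fed, over 25 min) |
| incoming ligand | 0.118 M | 0.118 M | 0.118 M | 0.118 M | 0.118 M (fed, over 25 min) | 0.118 M |
| protic impurity | 1.58 mM | 1.58 mM | 1.58 mM | 1.58 mM | 1.58 mM | 1.58 mM |
| remark | run made earlier | run made earlier | run made earlier | everything together at the start | all else is in the flask from the start; the feed brings no volume worth counting | all else is in the flask from the start; the feed brings no volume worth counting |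
| time |  |  |  | 30 min | 30 min | 30 min |

- zeta (time / min: complex with two exchanged / %, starting complex / %): 2.50: 3.4, 14.2; 5.00: 5.2, 7.4; 8.00: 8.1, 3.6; 10.0: 13.7, 2.7; 12.0: 13.6, 0.9; 15.0: 15.3, 1.0; 20.0: 20.3, 0
- epsilon (time / min: complex with two exchanged / %, starting complex / %): 2.50: 1.9, 13.2; 5.00: 3.4, 4.7; 8.00: 7.9, 1.2; 10.0: 9.8, 1.4; 12.0: 10.2, 0; 15.0: 13.0, 2.0; 20.0: 16.8, 0
- delta (time / min: complex with two exchanged / %, starting complex / %): 1.00: 0, 23.3; 3.00: 1.7, 5.8; 5.00: 4.9, 4.3; 8.00: 6.4, 2.0; 10.0: 6.4, 0.7; 15.0: 10.7, 0; 20.0: 9.7, 0.8

(each reading ± 1 percentage point)



* which flask leads in amount of complex with two exchanged, in percent of the starting complex charged ("all alike" within 1.5 percentage points) (birch / oak / alder / all alike)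
* how much complex with two exchanged is there at the end, in percent of the starting complex charged: birch
* how much complex with two exchanged is there at the end, in percent of the starting complex charged: oak
* how much complex with two exchanged is there at the end, in percent of the starting complex charged: alder

In the earlier runs [starting complex] fell fast, and I read its fall in two ways. Taken as first order, the zeta run gives 0.781 min⁻¹ from the reading at 2.50 min but 0.416 min⁻¹ from the one at 8.00 min, so that constant drifts within a single flask. Taken as second order in itself, the zeta reading at 5.00 min gives 31.7 L mol⁻¹ min⁻¹, but the same reckoning gives 19.4 L mol⁻¹ min⁻¹ from the delta reading at 1.00 min and 42.4 L mol⁻¹ min⁻¹ from the zeta reading at 8.00 min, so the highest of these readings is twice the lowest. Neither form holds cleanly, so I kept the zeta value at 5.00 min as a rough k with that spread on it, and it carries whatever the ligand takes as well.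

At the charge of birch and oak that makes 0.400 min. This is the self-life: the time in which starting complex halves against itself, one over k times [starting complex], the usual second-order half-life. Oak's feed lasts 62.5 self-lives, and at 6.25 min, when a quarter of its ligand is in, a loss at this rough k leaves 6.02% of the complex. In alder the fed complex should level off where a loss at this k carries the feed, near 0.00999 M, and the self-life there is 3.16 min, with the ligand in the flask from the start. So I committed to an order: oak last, birch and alder close together.

The forecast, made from the same runs, gave birch the lead, with 30% for birch, 22% for oak and 28% for alder, and said “Oak is the real unknown”.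

    complex with one exchanged + incoming ligand ⇌ leaving ligand + complex with two exchanged (K = 0.350, k = 0.00790 L mol⁻¹ s⁻¹)
    protic impurity + starting complex → quenched substrate (k = 2.00 L mol⁻¹ s⁻¹)
    2 starting complex → self-condensation product (k = 0.120 L mol⁻¹ s⁻¹)
    starting complex + incoming ligand ⇌ leaving ligand + complex with one exchanged (K = 1.90, k = 0.0550 L mol⁻¹ s⁻¹)
    leaving ligand → by-product carried off (k = 0.0320 s⁻¹)

The flasks put birch in the lead at 30 min: birch 26.3%, oak 6.33%, alder 24.6%. Oak's feed of 25 min is 62.5 self-lives long by my rough k, or 28.4 by the self-condensation step of the scheme taken by itself, whose life at that charge is 0.879 min, and at 25.0 min oak has turned 85.9% of its charge into self-condensation product, more than the 54.8% in birch at 30.0 min. In alder the level of 0.00999 M, reckoned with a k that carries the ligand's share too, stands beside a [starting complex] of 0.00963 M at 25.0 min, when self-condensation product holds 25.0% of the charge and the complexes with one and two exchanged together 60.8%.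

The runs stem from a simulated flask with made-up constants; scatter was added.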